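**Plan**

1. Feature: ring A is a resorcinol core with oxygen on C2 (OMe) and C6 (OAr), the carboxyl carbon on C1 between them, H on C4 and C5 and the (S)-acetoxyisopentyl chain on C3. This is the pattern formed when a vinylketene (C2–C5) is annulated with a 1-alkynyl ether (C6, C1).
2. Retrosynthesis: functional groups are adjusted first (CO2H from CH2OSiEt3, OAc from OTBS, the ring B enone C=C by Wittig from a masked aldehyde, ring B OH from OPMB, OMe from OH). Ring A is then cut at C1–C2, C2–C3, C4–C5 and C5–C6 into diazo enone 18 and aryloxyalkyne 11.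
3. 11 is cut at the alkyne–CH2O bond (formaldehyde) and at the O–alkyne bond (trichloroethylene plus phenol 4, from creosol). 18 is cut at its C=C (Wittig) and at the diazo carbon, back to L-leucic acid.
4. Forward: ring B is functionalised first (steps 1–7) and the chain 18 is made in parallel (steps 8–12). Ring A, the only ring formed, closes in step 13 with the diaryl ether oxygen already attached; the butenone chain is joined to ring B afterwards (step 16).
5. Stereochemistry: the single stereocentre (S) comes from L-leucic acid and never becomes a reacting centre; both E alkenes are set by stabilised-ylide Wittig reactions.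

Key step: step 13

Remark: the sp3 ring carbons of the non-isolated compounds 20 and 22 form without control and are written without configuration; both become aromatic carbons in 23.

**Route**

Step 1
Reactants: 1 creosol (2-methoxy-4-methylphenol)
Product: 2 2-hydroxy-3-methoxy-5-methylbenzaldehyde
Conditions: MgCl2, Et3N, (CH2O)n, MeCN, reflux; then 1 M HCl
Reagents that add atoms: paraformaldehyde (as formaldehyde), C=O
Why: Casnati–Skattebøl ortho-formylation, in which the magnesium phenoxide delivers formaldehyde to the only free ortho position (para is blocked by the methyl group) and a second formaldehyde oxidises the benzylic alkoxide by hydride transfer, so one regioisomer is expected.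

Step 2
Reactants: 2 2-hydroxy-3-methoxy-5-methylbenzaldehyde
Product: 3 2,3-dihydroxy-5-methylbenzaldehyde
Conditions: BBr3, CH2Cl2, −78 °C → rt; then H2O
Reagents that add atoms: none
Why: Lewis acid ether cleavage (bromide attacks the O-methyl group of the boron-complexed aryl ether) should free the catechol, while the formyl group only coordinates reversibly and is returned on hydrolysis.

Step 3
Reactants: 3 2,3-dihydroxy-5-methylbenzaldehyde
Product: 4 2-hydroxy-3-(4-methoxybenzyloxy)-5-methylbenzaldehyde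
Conditions: NaH (2.2 equiv), DMSO, rt; then PMBCl (1.0 equiv), rt; dilute HCl work-up
Reagents that add atoms: 4-methoxybenzyl chloride, COc1ccc(CCl)cc1
Why: Williamson etherification of the dianion, in which the 3-oxide is neither conjugated with nor chelated to the formyl group and is therefore the more nucleophilic oxygen, so one equivalent of PMBCl should alkylate O3 selectively.

Step 4
Reactants: 4 2-hydroxy-3-(4-methoxybenzyloxy)-5-methylbenzaldehyde; 5 trichloroethylene
Product: 6 2-[(E)-1,2-dichlorovinyloxy]-3-(4-methoxybenzyloxy)-5-methylbenzaldehyde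
Conditions: K2CO3, DMF, 70 °C
Reagents that add atoms: none
Why: Nucleophilic vinylic substitution by elimination–addition, in which base generates dichloroacetylene from trichloroethylene and the phenoxide adds to it in anti fashion, should give the (E)-1,2-dichlorovinyl aryl ether as is general for phenols.

Step 5
Reactants: 6 2-[(E)-1,2-dichlorovinyloxy]-3-(4-methoxybenzyloxy)-5-methylbenzaldehyde
Product: 7 2-{2-[(E)-1,2-dichlorovinyloxy]-3-(4-methoxybenzyloxy)-5-methylphenyl}-1,3-dioxolane
Conditions: HOCH2CH2OH, PPTS (cat.), benzene, reflux (Dean–Stark)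
Reagents that add atoms: ethylene glycol, OCCO
Why: Acid-catalysed acetalisation with azeotropic removal of water masks the aldehyde against the organolithium of the next step, and PPTS is mild enough for the PMB aryl ether and the electron-poor dichlorovinyl ether.

Step 6
Reactants: 7 2-{2-[(E)-1,2-dichlorovinyloxy]-3-(4-methoxybenzyloxy)-5-methylphenyl}-1,3-dioxolane
Product: 10 3-[2-(1,3-dioxolan-2-yl)-6-(4-methoxybenzyloxy)-4-methylphenoxy]prop-2-yn-1-ol, via chloroalkyne 8 (not isolated), via lithium acetylide 9 (not isolated)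
Conditions: n-BuLi (2.3 equiv), THF, −78 → −40 °C; then (CH2O)n, −40 °C → rt; H2O quench, Et3N-buffered silica
Reagents that add atoms: paraformaldehyde (as formaldehyde), C=O; n-butyllithium (lithium of intermediate 9 only), [Li]CCCC
Why: The dichlorovinyl ether route to ynol ethers applies, since dehydrochlorination by the first equivalent of n-BuLi gives chloroalkyne 8, lithium–chlorine exchange with the second gives acetylide 9, and 1,2-addition of 9 to formaldehyde should give the propargylic alcohol, which is kept away from acid because 3-alkoxypropargyl alcohols rearrange (Meyer–Schuster) easily.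

Step 7
Reactants: 10 3-[2-(1,3-dioxolan-2-yl)-6-(4-methoxybenzyloxy)-4-methylphenoxy]prop-2-yn-1-ol
Product: 11 {3-[2-(1,3-dioxolan-2-yl)-6-(4-methoxybenzyloxy)-4-methylphenoxy]prop-2-ynyloxy}triethylsilane
Conditions: Et3SiCl, imidazole, CH2Cl2, 0 °C
Reagents that add atoms: chlorotriethylsilane, CC[Si](Cl)(CC)CC
Why: Standard silylation of a primary alcohol with a chlorosilane and imidazole; the triethylsilyl group is chosen because one mild acid treatment later removes it together with the dioxolane while the secondary TBS ether stays.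

Step 8
Reactants: 12 (S)-2-hydroxy-4-methylpentanoic acid (L-leucic acid)
Product: 13 methyl (S)-2-hydroxy-4-methylpentanoate
Conditions: MeOH, AcCl (cat.), reflux
Reagents that add atoms: methanol, CO
Why: Fischer esterification with HCl generated from AcCl and MeOH, which does not involve the stereocentre.

Step 9
Reactants: 13 methyl (S)-2-hydroxy-4-methylpentanoate
Product: 14 methyl (S)-2-(tert-butyldimethylsilyloxy)-4-methylpentanoate
Conditions: TBSCl, imidazole, DMF, rt
Reagents that add atoms: tert-butylchlorodimethylsilane, CC(C)(C)[Si](C)(C)Cl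
Why: Imidazole-promoted O-silylation of the secondary alcohol gives a protecting group that survives hydride, ylide, amide base, light and heat and occurs at oxygen without touching the C–O bond.

Step 10
Reactants: 14 methyl (S)-2-(tert-butyldimethylsilyloxy)-4-methylpentanoate
Product: 15 (S)-2-(tert-butyldimethylsilyloxy)-4-methylpentanal
Conditions: i-Bu2AlH (1.1 equiv), CH2Cl2, −78 °C; then MeOH, aq. potassium sodium tartrate
Reagents that add atoms: none
Why: Partial ester reduction with i-Bu2AlH at −78 °C, in which the α-silyloxy group stabilises the tetrahedral aluminium hemiacetal until work-up, should stop at the aldehyde, and the cold non-basic conditions leave the α-stereocentre intact.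

Step 11
Reactants: 15 (S)-2-(tert-butyldimethylsilyloxy)-4-methylpentanal
Product: 16 (S,E)-5-(tert-butyldimethylsilyloxy)-7-methyloct-3-en-2-one
Conditions: Ph3P=CHC(O)CH3, CH2Cl2, rt → 40 °C
Reagents that add atoms: 1-(triphenylphosphoranylidene)propan-2-one, CC(=O)C=P(c1ccccc1)(c1ccccc1)c1ccccc1
Why: Wittig olefination with a stabilised acyl ylide under base-free conditions should give the (E)-enone through the preferred trans-oxaphosphetane without epimerising the α-silyloxy aldehyde.

Step 12
Reactants: 16 (S,E)-5-(tert-butyldimethylsilyloxy)-7-methyloct-3-en-2-one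
Product: 18 (S,E)-5-(tert-butyldimethylsilyloxy)-1-diazo-7-methyloct-3-en-2-one, via trifluoroacetyl diketone 17 (not isolated)
Conditions: LiN(SiMe3)2, THF, −78 °C; CF3CO2CH2CF3, −78 °C; dilute HCl wash; then MsN3, Et3N, H2O (1 equiv), MeCN, rt
Reagents that add atoms: methanesulfonyl azide, CS(=O)(=O)N=[N+]=[N-]; 2,2,2-trifluoroethyl trifluoroacetate (trifluoroacetyl group of intermediate 17 only), O=C(OCC(F)(F)F)C(F)(F)F
Why: Detrifluoroacetylative diazo transfer (Claisen activation followed by Regitz-type diazo transfer) applies, since kinetic deprotonation of the methyl group at −78 °C and trifluoroacetylation give diketone 17, which takes up the diazo group from MsN3 with loss of the trifluoroacetyl group as the N-sulfonylamide, while the γ-hydrogen at the stereocentre is not removed under kinetic conditions.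

Step 13
Reactants: 18 (S,E)-5-(tert-butyldimethylsilyloxy)-1-diazo-7-methyloct-3-en-2-one; 11 {3-[2-(1,3-dioxolan-2-yl)-6-(4-methoxybenzyloxy)-4-methylphenoxy]prop-2-ynyloxy}triethylsilane
Product: 23 6-[(1S)-1-(tert-butyldimethylsilyloxy)-3-methylbutyl]-3-[2-(1,3-dioxolan-2-yl)-6-(4-methoxybenzyloxy)-4-methylphenoxy]-2-[(triethylsilyloxy)methyl]phenol, via vinylketene 19 (not isolated), via 4-vinylcyclobutenone 20 (not isolated), via dienylketene 21 (not isolated), via cyclohexadienone 22 (not isolated)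
Conditions: 18 (1.3 equiv) added slowly to 11, hν (350 nm, Pyrex), degassed toluene, rt; then 80 °C
Reagents that add atoms: none
Why: Irradiation excites only the diazo enone, which loses N2 and undergoes Wolff rearrangement with 1,2-shift of the vinyl group (C4–C5) to (E)-vinylketene 19; the nucleophilic alkyne carbon of 11 (the one bearing CH2OSiEt3) attacks the ketene carbonyl carbon while the oxygen-bearing alkyne carbon bonds to the ketene α-carbon in a [2+2] cycloaddition (C1–C2 and C5–C6) to give 4-vinylcyclobutenone 20, which on warming opens reversibly in a four-electron electrocyclic reaction to dienylketene 21, and this closes by six-electron electrocyclisation (C2–C3) to dienone 22, which tautomerises to phenol 23. The closest known reaction is the second-generation Danheiser benzannulation of unsaturated diazo ketones with alkoxy- and siloxyalkynes, of which the aryloxyalkyne is a less electron-rich member of the same 1-alkynyl ether class. Ring A, the only ring formed, closes as a six-membered carbocycle by thermal disrotatory 6π electrocyclisation of the dienylketene after the [2+2] addition and four-membered ring opening have joined the two components. No stereocentre is created in the product, because the sp3 carbons of 20 and 22 vanish on aromatisation and the (S) carbinol carbon lies outside the reacting π system and is carried through unchanged. The step needs regioselectivity in the [2+2] event, secured by the polarisation of the ynol ether (OAr ends up meta to the new OH with the CH2OSiEt3 carbon between them), and it needs selective excitation and fast ketene capture, secured by 350 nm light that the benzyl aryl ether and aryloxyalkyne chromophores do not absorb and by slow addition of 18, which keeps the ketene concentration low. An aryloxy group, unlike an alkoxy group with β-hydrogens, cannot fragment by retro-ene reaction at 80 °C, and the doubly ortho-substituted product phenol should be acylated only slowly by residual ketene.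

Step 14
Reactants: 23 6-[(1S)-1-(tert-butyldimethylsilyloxy)-3-methylbutyl]-3-[2-(1,3-dioxolan-2-yl)-6-(4-methoxybenzyloxy)-4-methylphenoxy]-2-[(triethylsilyloxy)methyl]phenol
Product: 24 tert-butyl{(1S)-1-[4-[2-(1,3-dioxolan-2-yl)-6-(4-methoxybenzyloxy)-4-methylphenoxy]-2-methoxy-3-[(triethylsilyloxy)methyl]phenyl]-3-methylbutoxy}dimethylsilane
Conditions: MeI, Cs2CO3, DMF, rt
Reagents that add atoms: iodomethane, CI
Why: Williamson O-methylation of the caesium phenoxide, which is far more stable than any alkoxide that silyl migration could produce, should cap the new phenol as the methyl ether of the target.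

Step 15
Reactants: 24 tert-butyl{(1S)-1-[4-[2-(1,3-dioxolan-2-yl)-6-(4-methoxybenzyloxy)-4-methylphenoxy]-2-methoxy-3-[(triethylsilyloxy)methyl]phenyl]-3-methylbutoxy}dimethylsilane
Product: 25 2-{4-[(1S)-1-(tert-butyldimethylsilyloxy)-3-methylbutyl]-2-(hydroxymethyl)-3-methoxyphenoxy}-3-(4-methoxybenzyloxy)-5-methylbenzaldehyde
Conditions: AcOH–THF–H2O (3:1:1), 40 °C
Reagents that add atoms: water, O
Why: Acetal hydrolysis and solvolysis of the primary triethylsilyl ether both proceed in mild aqueous acid, whereas the hindered secondary TBS ether and the PMB aryl ether are stable at this acidity.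

Step 16
Reactants: 25 2-{4-[(1S)-1-(tert-butyldimethylsilyloxy)-3-methylbutyl]-2-(hydroxymethyl)-3-methoxyphenoxy}-3-(4-methoxybenzyloxy)-5-methylbenzaldehyde
Product: 26 (E)-4-{2-[4-[(1S)-1-(tert-butyldimethylsilyloxy)-3-methylbutyl]-2-(hydroxymethyl)-3-methoxyphenoxy]-3-(4-methoxybenzyloxy)-5-methylphenyl}but-3-en-2-one
Conditions: Ph3P=CHC(O)CH3, toluene, 80 °C
Reagents that add atoms: 1-(triphenylphosphoranylidene)propan-2-one, CC(=O)C=P(c1ccccc1)(c1ccccc1)c1ccccc1
Why: Wittig olefination of the only aldehyde present with the stabilised ylide should give the (E)-enone, and the free benzylic alcohol does not interfere.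

Step 17
Reactants: 26 (E)-4-{2-[4-[(1S)-1-(tert-butyldimethylsilyloxy)-3-methylbutyl]-2-(hydroxymethyl)-3-methoxyphenoxy]-3-(4-methoxybenzyloxy)-5-methylphenyl}but-3-en-2-one
Product: 27 3-[(1S)-1-(tert-butyldimethylsilyloxy)-3-methylbutyl]-2-methoxy-6-{2-(4-methoxybenzyloxy)-4-methyl-6-[(E)-3-oxobut-1-enyl]phenoxy}benzaldehyde
Conditions: Dess–Martin periodinane, CH2Cl2, rt
Reagents that add atoms: none
Why: Dess–Martin oxidation of the primary benzylic alcohol stops at the aldehyde under neutral conditions that leave the enone, the PMB ether and the TBS ether untouched.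

Step 18
Reactants: 27 3-[(1S)-1-(tert-butyldimethylsilyloxy)-3-methylbutyl]-2-methoxy-6-{2-(4-methoxybenzyloxy)-4-methyl-6-[(E)-3-oxobut-1-enyl]phenoxy}benzaldehyde
Product: 28 3-[(1S)-1-hydroxy-3-methylbutyl]-2-methoxy-6-{2-(4-methoxybenzyloxy)-4-methyl-6-[(E)-3-oxobut-1-enyl]phenoxy}benzaldehyde
Conditions: HF·pyridine, THF, 0 °C → rt
Reagents that add atoms: none
Why: Fluoride-driven silyl ether cleavage at silicon under weakly acidic, non-basic conditions avoids aldol chemistry of the methyl ketone and does not break the benzylic C–O bond, so the S configuration is retained.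

Step 19
Reactants: 28 3-[(1S)-1-hydroxy-3-methylbutyl]-2-methoxy-6-{2-(4-methoxybenzyloxy)-4-methyl-6-[(E)-3-oxobut-1-enyl]phenoxy}benzaldehyde
Product: 29 (1S)-1-[3-formyl-2-methoxy-4-{2-(4-methoxybenzyloxy)-4-methyl-6-[(E)-3-oxobut-1-enyl]phenoxy}phenyl]-3-methylbutyl acetate
Conditions: Ac2O, pyridine, DMAP (cat.), CH2Cl2, rt
Reagents that add atoms: acetic anhydride, CC(=O)OC(C)=O
Why: DMAP-catalysed O-acylation of the secondary alcohol takes place at oxygen and therefore with retention at the stereocentre.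

Step 20
Reactants: 29 (1S)-1-[3-formyl-2-methoxy-4-{2-(4-methoxybenzyloxy)-4-methyl-6-[(E)-3-oxobut-1-enyl]phenoxy}phenyl]-3-methylbutyl acetate
Product: 30 3-[(1S)-1-acetoxy-3-methylbutyl]-2-methoxy-6-{2-(4-methoxybenzyloxy)-4-methyl-6-[(E)-3-oxobut-1-enyl]phenoxy}benzoic acid
Conditions: NaClO2, NaH2PO4, 2-methyl-2-butene, t-BuOH–H2O, rt
Reagents that add atoms: sodium chlorite, [Na+].[O-]Cl=O
Why: Pinnick oxidation, in which chlorous acid adds to the hindered aldehyde and fragments to the acid while 2-methyl-2-butene scavenges HOCl, tolerates the enone, the acetate and the electron-rich rings.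

Step 21
Reactants: 30 3-[(1S)-1-acetoxy-3-methylbutyl]-2-methoxy-6-{2-(4-methoxybenzyloxy)-4-methyl-6-[(E)-3-oxobut-1-enyl]phenoxy}benzoic acid
Product: 31 3-[(1S)-1-acetoxy-3-methylbutyl]-6-{2-hydroxy-4-methyl-6-[(E)-3-oxobut-1-enyl]phenoxy}-2-methoxybenzoic acid (target)
Conditions: DDQ (1.5 equiv), CH2Cl2–pH 7 phosphate buffer, 0 °C → rt
Reagents that add atoms: none
Why: Oxidative PMB ether cleavage by DDQ (electron transfer from the anisyl ring, hydride loss to the oxocarbenium ion and hydrolysis) runs under neutral conditions that should spare the benzylic acetate, the enone and the carboxylic acid.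

**Compound list**

1 | creosol (2-methoxy-4-methylphenol) | Cc1ccc(O)c(OC)c1 | starting material
2 | 2-hydroxy-3-methoxy-5-methylbenzaldehyde | COc1cc(C)cc(C=O)c1O | intermediate
3 | 2,3-dihydroxy-5-methylbenzaldehyde | Cc1cc(O)c(O)c(C=O)c1 | intermediate
4 | 2-hydroxy-3-(4-methoxybenzyloxy)-5-methylbenzaldehyde | COc1ccc(COc2cc(C)cc(C=O)c2O)cc1 | intermediate
5 | trichloroethylene | ClC=C(Cl)Cl | starting material
6 | 2-[(E)-1,2-dichlorovinyloxy]-3-(4-methoxybenzyloxy)-5-methylbenzaldehyde | COc1ccc(COc2cc(C)cc(C=O)c2O/C(Cl)=C\Cl)cc1 | intermediate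
7 | 2-{2-[(E)-1,2-dichlorovinyloxy]-3-(4-methoxybenzyloxy)-5-methylphenyl}-1,3-dioxolane | COc1ccc(COc2cc(C)cc(C3OCCO3)c2O/C(Cl)=C\Cl)cc1 | intermediate
8 | 2-[2-(chloroethynyloxy)-3-(4-methoxybenzyloxy)-5-methylphenyl]-1,3-dioxolane (chloroalkyne) | COc1ccc(COc2cc(C)cc(C3OCCO3)c2OC#CCl)cc1 | intermediate
9 | lithium [2-(1,3-dioxolan-2-yl)-6-(4-methoxybenzyloxy)-4-methylphenoxy]ethynide (lithium acetylide) | COc1ccc(COc2cc(C)cc(C3OCCO3)c2OC#C[Li])cc1 | intermediate
10 | 3-[2-(1,3-dioxolan-2-yl)-6-(4-methoxybenzyloxy)-4-methylphenoxy]prop-2-yn-1-ol | COc1ccc(COc2cc(C)cc(C3OCCO3)c2OC#CCO)cc1 | intermediate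
11 | {3-[2-(1,3-dioxolan-2-yl)-6-(4-methoxybenzyloxy)-4-methylphenoxy]prop-2-ynyloxy}triethylsilane | COc1ccc(COc2cc(C)cc(C3OCCO3)c2OC#CCO[Si](CC)(CC)CC)cc1 | intermediate
12 | (S)-2-hydroxy-4-methylpentanoic acid (L-leucic acid) | CC(C)C[C@H](O)C(=O)O | starting material
13 | methyl (S)-2-hydroxy-4-methylpentanoate | CC(C)C[C@H](O)C(=O)OC | intermediate
14 | methyl (S)-2-(tert-butyldimethylsilyloxy)-4-methylpentanoate | CC(C)C[C@H](O[Si](C)(C)C(C)(C)C)C(=O)OC | intermediate
15 | (S)-2-(tert-butyldimethylsilyloxy)-4-methylpentanal | CC(C)C[C@H](O[Si](C)(C)C(C)(C)C)C=O | intermediate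
16 | (S,E)-5-(tert-butyldimethylsilyloxy)-7-methyloct-3-en-2-one | CC(=O)/C=C/[C@H](CC(C)C)O[Si](C)(C)C(C)(C)C | intermediate
17 | (S,E)-7-(tert-butyldimethylsilyloxy)-1,1,1-trifluoro-9-methyldec-5-ene-2,4-dione (trifluoroacetyl diketone) | O=C(CC(=O)/C=C/[C@H](CC(C)C)O[Si](C)(C)C(C)(C)C)C(F)(F)F | intermediate
18 | (S,E)-5-(tert-butyldimethylsilyloxy)-1-diazo-7-methyloct-3-en-2-one | [N-]=[N+]=CC(=O)/C=C/[C@H](CC(C)C)O[Si](C)(C)C(C)(C)C | intermediate
19 | (3E,5S)-5-(tert-butyldimethylsilyloxy)-7-methylocta-1,3-dien-1-one (vinylketene) | O=C=C/C=C/[C@H](CC(C)C)O[Si](C)(C)C(C)(C)C | intermediate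
20 | 3-[2-(1,3-dioxolan-2-yl)-6-(4-methoxybenzyloxy)-4-methylphenoxy]-4-[(1E,3S)-3-(tert-butyldimethylsilyloxy)-5-methylhex-1-enyl]-2-[(triethylsilyloxy)methyl]cyclobut-2-en-1-one (4-vinylcyclobutenone, C4 unassigned) | O=C1C(CO[Si](CC)(CC)CC)=C(Oc2c(OCc3ccc(OC)cc3)cc(C)cc2C4OCCO4)C1/C=C/[C@H](CC(C)C)O[Si](C)(C)C(C)(C)C | intermediate
21 | (3E,5E,7S)-7-(tert-butyldimethylsilyloxy)-3-[2-(1,3-dioxolan-2-yl)-6-(4-methoxybenzyloxy)-4-methylphenoxy]-9-methyl-2-[(triethylsilyloxy)methyl]deca-1,3,5-trien-1-one (dienylketene, ketene carbon and C5 cis across C3=C4) | O=C=C(CO[Si](CC)(CC)CC)/C(Oc1c(OCc2ccc(OC)cc2)cc(C)cc1C3OCCO3)=C\C=C\[C@H](CC(C)C)O[Si](C)(C)C(C)(C)C | intermediate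
22 | 6-[(1S)-1-(tert-butyldimethylsilyloxy)-3-methylbutyl]-3-[2-(1,3-dioxolan-2-yl)-6-(4-methoxybenzyloxy)-4-methylphenoxy]-2-[(triethylsilyloxy)methyl]cyclohexa-2,4-dien-1-one (cyclohexadienone, C6 unassigned) | O=C1C(CO[Si](CC)(CC)CC)=C(Oc2c(OCc3ccc(OC)cc3)cc(C)cc2C4OCCO4)C=CC1[C@H](CC(C)C)O[Si](C)(C)C(C)(C)C | intermediate
23 | 6-[(1S)-1-(tert-butyldimethylsilyloxy)-3-methylbutyl]-3-[2-(1,3-dioxolan-2-yl)-6-(4-methoxybenzyloxy)-4-methylphenoxy]-2-[(triethylsilyloxy)methyl]phenol | Oc1c([C@H](CC(C)C)O[Si](C)(C)C(C)(C)C)ccc(Oc2c(OCc3ccc(OC)cc3)cc(C)cc2C4OCCO4)c1CO[Si](CC)(CC)CC | intermediate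
24 | tert-butyl{(1S)-1-[4-[2-(1,3-dioxolan-2-yl)-6-(4-methoxybenzyloxy)-4-methylphenoxy]-2-methoxy-3-[(triethylsilyloxy)methyl]phenyl]-3-methylbutoxy}dimethylsilane | COc1c([C@H](CC(C)C)O[Si](C)(C)C(C)(C)C)ccc(Oc2c(OCc3ccc(OC)cc3)cc(C)cc2C4OCCO4)c1CO[Si](CC)(CC)CC | intermediate
25 | 2-{4-[(1S)-1-(tert-butyldimethylsilyloxy)-3-methylbutyl]-2-(hydroxymethyl)-3-methoxyphenoxy}-3-(4-methoxybenzyloxy)-5-methylbenzaldehyde | COc1c([C@H](CC(C)C)O[Si](C)(C)C(C)(C)C)ccc(Oc2c(OCc3ccc(OC)cc3)cc(C)cc2C=O)c1CO | intermediate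
26 | (E)-4-{2-[4-[(1S)-1-(tert-butyldimethylsilyloxy)-3-methylbutyl]-2-(hydroxymethyl)-3-methoxyphenoxy]-3-(4-methoxybenzyloxy)-5-methylphenyl}but-3-en-2-one | COc1c([C@H](CC(C)C)O[Si](C)(C)C(C)(C)C)ccc(Oc2c(OCc3ccc(OC)cc3)cc(C)cc2/C=C/C(C)=O)c1CO | intermediate
27 | 3-[(1S)-1-(tert-butyldimethylsilyloxy)-3-methylbutyl]-2-methoxy-6-{2-(4-methoxybenzyloxy)-4-methyl-6-[(E)-3-oxobut-1-enyl]phenoxy}benzaldehyde | COc1c([C@H](CC(C)C)O[Si](C)(C)C(C)(C)C)ccc(Oc2c(OCc3ccc(OC)cc3)cc(C)cc2/C=C/C(C)=O)c1C=O | intermediate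
28 | 3-[(1S)-1-hydroxy-3-methylbutyl]-2-methoxy-6-{2-(4-methoxybenzyloxy)-4-methyl-6-[(E)-3-oxobut-1-enyl]phenoxy}benzaldehyde | COc1c([C@H](CC(C)C)O)ccc(Oc2c(OCc3ccc(OC)cc3)cc(C)cc2/C=C/C(C)=O)c1C=O | intermediate
29 | (1S)-1-[3-formyl-2-methoxy-4-{2-(4-methoxybenzyloxy)-4-methyl-6-[(E)-3-oxobut-1-enyl]phenoxy}phenyl]-3-methylbutyl acetate | COc1c([C@H](CC(C)C)OC(C)=O)ccc(Oc2c(OCc3ccc(OC)cc3)cc(C)cc2/C=C/C(C)=O)c1C=O | intermediate
30 | 3-[(1S)-1-acetoxy-3-methylbutyl]-2-methoxy-6-{2-(4-methoxybenzyloxy)-4-methyl-6-[(E)-3-oxobut-1-enyl]phenoxy}benzoic acid | COc1c([C@H](CC(C)C)OC(C)=O)ccc(Oc2c(OCc3ccc(OC)cc3)cc(C)cc2/C=C/C(C)=O)c1C(=O)O | intermediate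
31 | 3-[(1S)-1-acetoxy-3-methylbutyl]-6-{2-hydroxy-4-methyl-6-[(E)-3-oxobut-1-enyl]phenoxy}-2-methoxybenzoic acid | COc1c([C@H](CC(C)C)OC(C)=O)ccc(Oc2c(O)cc(C)cc2/C=C/C(C)=O)c1C(=O)O | target

**Step count and risks**

Total step count: 21. Longest linear sequence: 16 steps (steps 1–7 and 13–21, from creosol).

Steps most likely to fail:

1. Step 13. The hindered aryloxyalkyne is a weaker nucleophile than alkoxy- or siloxyalkynes and may capture the vinylketene too slowly, so that ketene dimerisation, acylation of the product phenol or photodegradation of the ynol ether takes over. The fallback sets out from 18 and comes back at 25; ring A is built with a siloxyalkyne and the diaryl ether is made afterwards by nucleophilic aromatic substitution.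
   - Diazo ketone 18 would be irradiated as in step 13 with the siloxyalkyne tert-butyldimethyl{[3-(triisopropylsilyloxy)prop-2-ynyl]oxy}silane F1, which would be made from ethyl (tert-butyldimethylsilyloxy)acetate by ynolate formation of the Kowalski ester homologation type (LiCHBr2, then n-BuLi) and O-silylation with i-Pr3SiOTf. This should give 2-[(tert-butyldimethylsilyloxy)methyl]-6-[(1S)-1-(tert-butyldimethylsilyloxy)-3-methylbutyl]-3-(triisopropylsilyloxy)phenol F2.
   - O-Methylation (MeI, Cs2CO3, DMF) would give tert-butyl{(1S)-1-[3-[(tert-butyldimethylsilyloxy)methyl]-2-methoxy-4-(triisopropylsilyloxy)phenyl]-3-methylbutoxy}dimethylsilane F3. Selective cleavage of the aryl silyl ether (Bu4NF, 1 equiv, THF, −78 → 0 °C) would give 2-[(tert-butyldimethylsilyloxy)methyl]-4-[(1S)-1-(tert-butyldimethylsilyloxy)-3-methylbutyl]-3-methoxyphenol F4.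
   - In parallel, commercial 2-fluoro-5-methylphenol would be converted (PMBCl, K2CO3, DMF) to 1-fluoro-2-(4-methoxybenzyloxy)-4-methylbenzene F5. Lithiation next to fluorine and formylation (n-BuLi, PMDTA, THF, −78 °C; then DMF) would give 2-fluoro-3-(4-methoxybenzyloxy)-5-methylbenzaldehyde F6.
   - Substitution of the formyl-activated fluoride of F6 by the phenoxide of F4 (Cs2CO3, DMF, 80 °C) would give 2-{2-[(tert-butyldimethylsilyloxy)methyl]-4-[(1S)-1-(tert-butyldimethylsilyloxy)-3-methylbutyl]-3-methoxyphenoxy}-3-(4-methoxybenzyloxy)-5-methylbenzaldehyde F7. Selective removal of the primary silyl ether (HF·pyridine, pyridine, THF, 0 °C) would return to hydroxy aldehyde 25.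

2. Step 6. The lithium aryloxyacetylide may form incompletely or be lost to competing lithiation at the PMB methylene or next to the acetal, its addition to polymeric formaldehyde may be sluggish, and the propargylic alcohol may rearrange during isolation. The fallback sets out from 4 and comes back at 11 without any organolithium or free propargylic alcohol.
   - Phenol 4 would be acetalised (HOCH2CH2OH, PPTS, benzene, reflux) to 2-(1,3-dioxolan-2-yl)-6-(4-methoxybenzyloxy)-4-methylphenol F8.
   - F8 would be coupled under copper catalysis (CuI, 2,2'-bipyridine, K3PO4, toluene, 80 °C) with (3,3-dibromoallyloxy)triethylsilane F9, itself made from (triethylsilyloxy)acetaldehyde by Ramirez olefination (CBr4, PPh3). Coupling at the C–Br bond trans to the chain should give triethyl{[(Z)-3-bromo-3-[2-(1,3-dioxolan-2-yl)-6-(4-methoxybenzyloxy)-4-methylphenoxy]prop-2-enyl]oxy}silane F10.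
   - Anti elimination of HBr (KOt-Bu, THF, 0 °C) would give ynol ether 11.

3. Step 21. Oxidation of an aryl PMB ether by DDQ may be sluggish, and the liberated electron-rich phenol or the benzylic positions may be over-oxidised while the acetate and the free acid are present. The fallback sets out from 27 and comes back at 31; the ring B phenol is unmasked earlier by acidolysis and carried as its acetate.
   - Treatment of 27 with CF3CO2H and anisole (CH2Cl2, 0 °C) would give 3-[(1S)-1-(tert-butyldimethylsilyloxy)-3-methylbutyl]-6-{2-hydroxy-4-methyl-6-[(E)-3-oxobut-1-enyl]phenoxy}-2-methoxybenzaldehyde F11.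
   - Desilylation (HF·pyridine, THF) would give 3-[(1S)-1-hydroxy-3-methylbutyl]-6-{2-hydroxy-4-methyl-6-[(E)-3-oxobut-1-enyl]phenoxy}-2-methoxybenzaldehyde F12.
   - Double acetylation (Ac2O, pyridine, DMAP) would give (1S)-1-[4-{2-acetoxy-4-methyl-6-[(E)-3-oxobut-1-enyl]phenoxy}-3-formyl-2-methoxyphenyl]-3-methylbutyl acetate F13.
   - Pinnick oxidation as in step 20 would give 3-[(1S)-1-acetoxy-3-methylbutyl]-6-{2-acetoxy-4-methyl-6-[(E)-3-oxobut-1-enyl]phenoxy}-2-methoxybenzoic acid F14.
   - Chemoselective cleavage of the aryl acetate in the presence of the alkyl acetate (NH4OAc, MeOH–H2O, rt) would give target 31.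

**Further compounds**

F1 | step 13 | tert-butyldimethyl{[3-(triisopropylsilyloxy)prop-2-ynyl]oxy}silane | CC(C)[Si](OC#CCO[Si](C)(C)C(C)(C)C)(C(C)C)C(C)C
F2 | step 13 | 2-[(tert-butyldimethylsilyloxy)methyl]-6-[(1S)-1-(tert-butyldimethylsilyloxy)-3-methylbutyl]-3-(triisopropylsilyloxy)phenol | Oc1c([C@H](CC(C)C)O[Si](C)(C)C(C)(C)C)ccc(O[Si](C(C)C)(C(C)C)C(C)C)c1CO[Si](C)(C)C(C)(C)C
F3 | step 13 | tert-butyl{(1S)-1-[3-[(tert-butyldimethylsilyloxy)methyl]-2-methoxy-4-(triisopropylsilyloxy)phenyl]-3-methylbutoxy}dimethylsilane | COc1c([C@H](CC(C)C)O[Si](C)(C)C(C)(C)C)ccc(O[Si](C(C)C)(C(C)C)C(C)C)c1CO[Si](C)(C)C(C)(C)C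
F4 | step 13 | 2-[(tert-butyldimethylsilyloxy)methyl]-4-[(1S)-1-(tert-butyldimethylsilyloxy)-3-methylbutyl]-3-methoxyphenol | COc1c([C@H](CC(C)C)O[Si](C)(C)C(C)(C)C)ccc(O)c1CO[Si](C)(C)C(C)(C)C
F5 | step 13 | 1-fluoro-2-(4-methoxybenzyloxy)-4-methylbenzene | COc1ccc(COc2cc(C)ccc2F)cc1
F6 | step 13 | 2-fluoro-3-(4-methoxybenzyloxy)-5-methylbenzaldehyde | COc1ccc(COc2cc(C)cc(C=O)c2F)cc1
F7 | step 13 | 2-{2-[(tert-butyldimethylsilyloxy)methyl]-4-[(1S)-1-(tert-butyldimethylsilyloxy)-3-methylbutyl]-3-methoxyphenoxy}-3-(4-methoxybenzyloxy)-5-methylbenzaldehyde | COc1c([C@H](CC(C)C)O[Si](C)(C)C(C)(C)C)ccc(Oc2c(OCc3ccc(OC)cc3)cc(C)cc2C=O)c1CO[Si](C)(C)C(C)(C)C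
F8 | step 6 | 2-(1,3-dioxolan-2-yl)-6-(4-methoxybenzyloxy)-4-methylphenol | COc1ccc(COc2cc(C)cc(C3OCCO3)c2O)cc1
F9 | step 6 | (3,3-dibromoallyloxy)triethylsilane | CC[Si](CC)(CC)OCC=C(Br)Br
F10 | step 6 | triethyl{[(Z)-3-bromo-3-[2-(1,3-dioxolan-2-yl)-6-(4-methoxybenzyloxy)-4-methylphenoxy]prop-2-enyl]oxy}silane | CC[Si](CC)(CC)OC/C=C(\Br)Oc1c(OCc2ccc(OC)cc2)cc(C)cc1C3OCCO3
F11 | step 21 | 3-[(1S)-1-(tert-butyldimethylsilyloxy)-3-methylbutyl]-6-{2-hydroxy-4-methyl-6-[(E)-3-oxobut-1-enyl]phenoxy}-2-methoxybenzaldehyde | COc1c([C@H](CC(C)C)O[Si](C)(C)C(C)(C)C)ccc(Oc2c(O)cc(C)cc2/C=C/C(C)=O)c1C=O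
F12 | step 21 | 3-[(1S)-1-hydroxy-3-methylbutyl]-6-{2-hydroxy-4-methyl-6-[(E)-3-oxobut-1-enyl]phenoxy}-2-methoxybenzaldehyde | COc1c([C@H](CC(C)C)O)ccc(Oc2c(O)cc(C)cc2/C=C/C(C)=O)c1C=O
F13 | step 21 | (1S)-1-[4-{2-acetoxy-4-methyl-6-[(E)-3-oxobut-1-enyl]phenoxy}-3-formyl-2-methoxyphenyl]-3-methylbutyl acetate | COc1c([C@H](CC(C)C)OC(C)=O)ccc(Oc2c(OC(C)=O)cc(C)cc2/C=C/C(C)=O)c1C=O
F14 | step 21 | 3-[(1S)-1-acetoxy-3-methylbutyl]-6-{2-acetoxy-4-methyl-6-[(E)-3-oxobut-1-enyl]phenoxy}-2-methoxybenzoic acid | COc1c([C@H](CC(C)C)OC(C)=O)ccc(Oc2c(OC(C)=O)cc(C)cc2/C=C/C(C)=O)c1C(=O)O
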